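At late times the target in the eta and epsilon runs was falling along with the substrate, and that is where I began my reckoning for the flask asked about, which carries 0.900 mM of capture agent against 0.45 mM and 1.8 mM in those runs.

the same everywhere: substrate 18 mM; first nucleophile 10.8 mM; second nucleophile 32.4 mM

| flask | capture agent | remark | time |
|---|---|---|---|
| eta | 0.45 mM | run made earlier |  |
| epsilon | 1.8 mM | run made earlier |  |
| flask | 0.900 mM |  | 15 d |

| run | time / d | target / % | substrate / % |
|---|---|---|---|
| eta | 0.125 | 4.9 | 83.8 |
| eta | 0.500 | 9.9 | 52.7 |
| eta | 2.00 | 3.1 | 7.9 |
| eta | 10.0 | 0.1 | 0.5 |
| epsilon | 0.125 | 7.4 | 85.4 |
| epsilon | 0.500 | 10.0 | 50.7 |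
| epsilon | 2.00 | 3.1 | 6.7 |
| epsilon | 10.0 | 0.6 | 0 |

(standard deviation of a reading: 1 percentage point)

- the moment within 15 d at which there is most target
- the amount of target, in percent of the substrate charged, at that time
- earliest time at which at least nineteen twentieths of that best amount are there, in d
- latest time at which they still are, in d



I built the flask up one process at a time. The main step is the loss of substrate, and between 0.500 d and 2.00 d the two runs pooled gave a first-order constant of 1.31 /d. Then I added the supply of target: at 2.00 d the pooled ratio of target to substrate was 42.5%, and I took that as the level the ratio climbs towards. But at 0.500 d the ratio stood at 19.2%, so the target lags, and the gap closes at 1.21 /d. Added to the substrate's constant, this means the target clears at 2.51 /d, faster than the substrate decays. The two constants give a crossing, the moment at which the target's loss overtakes its supply, at 0.543 d. The amount of target standing at that moment, the crossing yield 10.1%, is the quantity I carried forward. Last came the capture agent: between the two runs the target at 0.500 d read 9.9% and 10.0%, with a scatter of 1 percentage point, so I left it out of the reckoning.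

The forecast, saying “So I expect 0.9 mM to behave like both runs.”, gave 10.2% at 0.5 d against my 10.1% at 0.543 d, with a window from 0.36 d to 0.72 d.

The flask reached 9.89% at 0.482 d, and the window asked for ran from 0.327 d to 0.703 d.

    second nucleophile + open intermediate → other capture product (k = 17.0 /M/h)
    open intermediate + capture agent → trapped intermediate (k = 1.70 /M/h)
    first nucleophile + open intermediate ⇌ target (K = 170 /M, k = 120 /M/h)
    substrate → open intermediate (k = 0.0550 /h)

Removing the step into trapped intermediate leaves that peak practically unchanged, and my crossing yield lay 0.21 points above it, with the crossing 0.0610 d after the peak.

In the neighbouring flask with 31 mM of substrate, my two first-order constants hold no substrate charge, so the crossing yield stays at 10.1% of the charge. That flask gave 9.57%.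

The data are calculated for substances that don't exist; scatter was added.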